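**The gap.** Far more left-handed product than right-handed product stands in the epsilon run at its last reading, 54.1% against 2.3%, and the two new flasks are judged on that gap.

| setting | zeta | theta | gamma | epsilon | south-east | west |
|---|---|---|---|---|---|---|
| left-handed substrate | 0.10 M | 0.10 M | 0.10 M | 0.10 M | 0.10 M | 0.10 M |
| right-handed substrate | 0.10 M | 0.10 M | 0.10 M | 0.10 M | 0.10 M | 0.10 M |
| partner | 3 equiv | 3 equiv | 3 equiv | 3 equiv | 3.00 equiv | 3.00 equiv |
| free catalyst | 0.22 mol% | 0.33 mol% | 0.47 mol% | 0.5 mol% | 0.5 mol% | 0.25 mol% |
| racemization catalyst | 0.21 mol% | 0.21 mol% | 0.21 mol% | 0.21 mol% | 0.21 mol% | 0.15 mol% |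
| added ligand | 0.62 mM | 0.62 mM | 0.62 mM | 1.1 mM | 0.62 mM | 1.0 mM |
| temperature | 45 °C | 56 °C | 45 °C | 56 °C | 50 °C | 50 °C |
| remark | run made earlier | run made earlier | run made earlier | run made earlier |  |  |
| time |  |  |  |  | 5.0 d | 5.0 d |

- zeta (time / d: left-handed product / %, right-handed product / %): 0.208: 3.4, 0; 0.417: 5.5, 0; 0.625: 7.8, 0; 1.25: 15.1, 0.9; 2.50: 26.1, 0.3
- theta (time / d: left-handed product / %, right-handed product / %): 0.208: 6.3, 0.1; 0.417: 13.7, 0.3; 0.625: 18.9, 0; 1.25: 31.7, 1.9; 2.50: 49.0, 2.2
- gamma (time / d: left-handed product / %, right-handed product / %): 0.208: 6.6, 0; 0.417: 10.1, 0.1; 0.625: 16.2, 0.1; 1.25: 28.1, 1.4; 2.50: 44.4, 1.2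
- epsilon (time / d: left-handed product / %, right-handed product / %): 0.500: 18.3, 0.5; 1.04: 31.2, 1.7; 1.67: 43.1, 2.2; 2.08: 48.9, 2.3; 2.50: 54.1, 2.3

(standard deviation of a reading: 0.5 percentage points)

- free catalyst is single-handed; left-handed substrate and right-handed substrate are mirror images of each other, charged as a racemate, each of them at the stated concentration
- the analysis behind the earlier runs scatters by 0.5 percentage points, standard deviation
- an excess is the difference of the two amounts in percent of their sum
- an excess is below zero if the other one leads
- no earlier run changes the charge of racemization catalyst; that part of a forecast is a guess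

* which one finishes higher in excess of left-handed product over right-handed product ("neither" within 2 percentage points) (south-east / west / neither)
* excess of left-handed product over right-handed product at the end, south-east
* excess of left-handed product over right-handed product at the end, west

**Main step.** With the main step by itself, free catalyst and partner turn left-handed substrate into left-handed product. The excess is then 100%, and left-handed product stops at the share of that substrate in the charge, 50.0%.

**Slow step.** The passing of right-handed substrate into right-handed product is taken to use the same free catalyst and partner. Both charges therefore stand in both rates and cancel from their ratio. That ratio is a constant times left-handed over right-handed substrate, and in this pair of steps the left-handed substrate thins first.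

**Racemization.** The third process, through the racemization catalyst, interconverts the substrates. The epsilon run passes the cap, 54.1% against 50.0%, so right-handed substrate is feeding left-handed substrate there. The last readings of theta and epsilon, pooled at 56 °C, give 22.9 left-handed product per right-handed product. This ratio, a reading with its scatter and taken as if the substrates stood equal, is the selectivity factor. Zeta and gamma at 45 °C read 47.0, but on smaller right-handed readings, which the scatter of 0.5 percentage points blurs.

**Own reckoning.** With substrates near equal, the excess is the factor less one over the factor plus one, 91.6%, and this reckoning carries the factor from 56 °C to 50 °C unchanged. Added ligand and free catalyst are taken to act on both rates alike, so this reckoning gives south-east and west the same number. The effect of west's charge of racemization catalyst, 0.15 mol%, remains a guess.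

**The forecast.** It gives 93% for south-east, 94% for west, and neither. Its excess for south-east stands above this reckoning, though the choice is the same, and it remarks: “West is less certain because its racemization charge is untested.”

**The outcome.** South-east ends at 90.5% and west at 91.0%, so the answer is neither.

    partner + free catalyst + left-handed substrate → free catalyst + left-handed product (k = 5.80 M⁻² min⁻¹, Ea = 51.0 kJ mol⁻¹)
    partner + free catalyst + right-handed substrate → free catalyst + right-handed product (k = 0.250 M⁻² min⁻¹, Ea = 70.0 kJ mol⁻¹)
    left-handed substrate + racemization catalyst ⇌ right-handed substrate + racemization catalyst, rate k3*[racemization catalyst]*[left-handed substrate] forward; the back reaction follows from the equilibrium constant (k = 19.0 M⁻¹ min⁻¹, Ea = 71.0 kJ mol⁻¹)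
    2 racemization catalyst → spent catalyst (k = 2.30 M⁻¹ min⁻¹, Ea = 51.0 kJ mol⁻¹)
    free catalyst + added ligand ⇌ idle complex, settled at all times (K = 1000 M⁻¹, ΔH = 28.0 kJ mol⁻¹)
    (constants at 50 °C)

In west at 5.00 d, 46.9% of the catalyst stands as idle complex and 83.2% of the racemization catalyst as spent catalyst, yet neither the parking nor the loss makes a difference to the excess. South-east ends with 11.0% left-handed against 14.3% right-handed substrate, and the factor of 22.9 applied to that pair gives a lower rate ratio of 17.6. The neighbour of west with 0.062 mol% of free catalyst ends at 91.5%, against 91.6% from the factor.

The readings are calculated with constants of no real substance.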